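**Retrosynthetic overview**

1. The last step is a global hydrogenolysis: three benzyl ethers and one benzyl ester of a fully protected tridepside are removed, the two aryl ester links stay.
2. The strategy rests on ring C, where C1 bears the carboxyl, C2 the methoxy group, C4 the aryl ester oxygen and C6 the methyl group. This is the imprint of a 1,1-dimethoxy-3-oxybutadiene joined to a but-2-ynoate, so ring C bonds C1–C2 and C5–C6 are cut.
3. The diene is the enol ester of 4,4-dimethoxybut-3-en-2-one with the benzylated A–B depside acid, made by O-acylation of the potassium dienolate with the acid chloride.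
4. The A–B acid comes from two molecules of orsellinic acid: ring A as its dibenzyl ether acid, ring B as allyl orsellinate acylated at the unchelated 4-OH, then 2-O-benzylation and deallylation.
5. Ring order: rings A and B are taken preformed from orsellinic acid; ring C is the only ring built and is formed last, directly before deprotection.

Key step: step 11

Remark on the chemistry: the target has no stereocentre, so no stereocontrol is needed; compounds 1, 2, 5, 12, 13 and 17 are assumed to be commercial.

**Route**

Step 1
Reactants: 1 orsellinic acid (2,4-dihydroxy-6-methylbenzoic acid); 2 benzyl bromide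
Product: 3 benzyl 2,4-bis(benzyloxy)-6-methylbenzoate
Conditions: BnBr (3.5 equiv), K2CO3 (4 equiv), DMF, rt then 60 °C
Reagents that add atoms: benzyl bromide, BrCc1ccccc1
Why: Exhaustive Williamson alkylation, in which the carboxylate and the free 4-OH react at room temperature and the hydrogen-bonded 2-OH follows on warming, so one operation masks all three acidic groups of ring A as benzyl groups.

Step 2
Reactants: 3 benzyl 2,4-bis(benzyloxy)-6-methylbenzoate
Product: 4 2,4-bis(benzyloxy)-6-methylbenzoic acid
Conditions: KOH (5 equiv), DMSO/H2O (4:1), 80 °C; then 1 M HCl to pH 2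
Reagents that add atoms: potassium hydroxide, [K+].[OH-]
Why: Saponification of the hindered 2,6-disubstituted benzyl ester needs hot KOH in aqueous DMSO, conditions to which aryl benzyl ethers are inert, and acidification returns the free ring A acid.

Step 3
Reactants: 1 orsellinic acid; 5 allyl bromide
Product: 6 allyl 2,4-dihydroxy-6-methylbenzoate (allyl orsellinate)
Conditions: allyl bromide (1.1 equiv), KHCO3 (1.2 equiv), DMF, rt
Reagents that add atoms: allyl bromide, C=CCBr
Why: Hydrogen carbonate deprotonates only the carboxylic acid, so SN2 alkylation by allyl bromide gives the allyl ester and leaves both phenols free, at room temperature where orsellinic acid does not decarboxylate.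

Step 4
Reactants: 4 2,4-bis(benzyloxy)-6-methylbenzoic acid; 6 allyl orsellinate
Product: 8 allyl 4-[2,4-bis(benzyloxy)-6-methylbenzoyloxy]-2-hydroxy-6-methylbenzoate, via mixed trifluoroacetic anhydride 7 (not isolated)
Conditions: (CF3CO)2O (2.5 equiv), PhMe, 0 °C to rt; aq. NaHCO3 work-up
Reagents that add atoms: none
Why: Classical depside condensation, in which trifluoroacetic anhydride turns the electron-rich acid into mixed anhydride 7 (an acylium source) that acylates the free 4-OH of 6, whereas the 2-OH is held in a hydrogen bond to the neighbouring ester carbonyl and stays free; any aryl trifluoroacetate is hydrolysed on work-up.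

Step 5
Reactants: 8 allyl 4-[2,4-bis(benzyloxy)-6-methylbenzoyloxy]-2-hydroxy-6-methylbenzoate; 2 benzyl bromide
Product: 9 allyl 2-(benzyloxy)-4-[2,4-bis(benzyloxy)-6-methylbenzoyloxy]-6-methylbenzoate
Conditions: BnBr (1.5 equiv), K2CO3 (2 equiv), DMF, 40 °C
Reagents that add atoms: benzyl bromide, BrCc1ccccc1
Why: Williamson etherification of the remaining chelated phenol; the hindered 2,6-disubstituted aryl ester and the allyl ester should not react with phenoxide or carbonate at this temperature.

Step 6
Reactants: 9 allyl 2-(benzyloxy)-4-[2,4-bis(benzyloxy)-6-methylbenzoyloxy]-6-methylbenzoate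
Product: 10 2-(benzyloxy)-4-[2,4-bis(benzyloxy)-6-methylbenzoyloxy]-6-methylbenzoic acid
Conditions: Pd(PPh3)4 (5 mol %), N-methylaniline (3 equiv), THF, rt; 1 M HCl wash
Reagents that add atoms: none
Why: Tsuji–Trost deallylation, in which zerovalent palladium ionises the allyl ester to a π-allyl complex that is intercepted by N-methylaniline, a scavenger too weakly nucleophilic to aminolyse the aryl ester, while the benzyl ethers are untouched.

Step 7
Reactants: 10 2-(benzyloxy)-4-[2,4-bis(benzyloxy)-6-methylbenzoyloxy]-6-methylbenzoic acid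
Product: 11 2-(benzyloxy)-4-[2,4-bis(benzyloxy)-6-methylbenzoyloxy]-6-methylbenzoyl chloride
Conditions: (COCl)2 (1.5 equiv), DMF (cat.), CH2Cl2, 0 °C to rt; evaporate with PhMe, use crude
Reagents that add atoms: oxalyl chloride, ClC(=O)C(=O)Cl
Why: Vilsmeier-type activation by oxalyl chloride and catalytic DMF converts the hindered acid into its chloride under mild conditions with only gaseous by-products, and the benzyl ethers and the depside ester tolerate the short exposure to HCl.

Step 8
Reactants: 12 1,1-dimethoxyethene; 13 acetyl chloride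
Product: 14 4,4-dimethoxybut-3-en-2-one
Conditions: AcCl (1.0 equiv), Et3N (1.2 equiv), Et2O, 0 °C to rt; filter, distil under reduced pressure
Reagents that add atoms: acetyl chloride, CC(=O)Cl
Why: Acylation of a ketene acetal at its nucleophilic β-carbon by an acid chloride, with triethylamine taking up HCl so that the acid-labile ketene acetal and the product survive.

Step 9
Reactants: 14 4,4-dimethoxybut-3-en-2-one; 11 2-(benzyloxy)-4-[2,4-bis(benzyloxy)-6-methylbenzoyloxy]-6-methylbenzoyl chloride
Product: 16 4,4-dimethoxybuta-1,3-dien-2-yl 2-(benzyloxy)-4-[2,4-bis(benzyloxy)-6-methylbenzoyloxy]-6-methylbenzoate, via potassium dienolate 15 (not isolated)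
Conditions: 14 (1.2 equiv), KN(SiMe3)2 (1.1 equiv), THF, −78 °C; then 11 (1.0 equiv) in THF, −78 to 0 °C; pH 7 buffer; rapid filtration through Et3N-deactivated silica
Reagents that add atoms: none
Why: Kinetic deprotonation of the only enolisable position, the acetyl methyl group, gives the cross-conjugated potassium dienolate, and enolate acylation should occur on oxygen because of the dissociated potassium counter-ion and the 2,6-disubstituted acid chloride that disfavours C-acylation; the ketone is kept in slight excess so that no amide base meets the aryl esters.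

Step 10
Reactants: 17 but-2-ynoic acid; 2 benzyl bromide
Product: 18 benzyl but-2-ynoate
Conditions: BnBr (1.0 equiv), KHCO3 (1.2 equiv), DMF, rt
Reagents that add atoms: benzyl bromide, BrCc1ccccc1
Why: SN2 alkylation of the carboxylate with benzyl bromide under hydrogen carbonate, a base too weak to add to the ynoate or to isomerise it to the allenoate.

Step 11
Reactants: 16 4,4-dimethoxybuta-1,3-dien-2-yl 2-(benzyloxy)-4-[2,4-bis(benzyloxy)-6-methylbenzoyloxy]-6-methylbenzoate; 18 benzyl but-2-ynoate
Product: 20 benzyl 4-{2-(benzyloxy)-4-[2,4-bis(benzyloxy)-6-methylbenzoyloxy]-6-methylbenzoyloxy}-2-methoxy-6-methylbenzoate (tetrabenzyl-protected tridepside), via dimethoxycyclohexadiene cycloadduct 19 (not isolated)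
Conditions: 18 (4 equiv), BHT (cat.), PhMe (about 2 M), sealed tube, 120 °C; then silica gel, CH2Cl2, rt
Reagents that add atoms: none
Why: This is a thermal, asynchronous Diels–Alder reaction of normal electron demand: the CH2 terminus of diene 16, made nucleophilic through conjugation with the two methoxy groups and by the acyloxy oxygen on the adjacent carbon, bonds to the methyl-bearing β-carbon of ynoate 18 (ring C bond C5–C6), and the acetal carbon bonds to the α-carbon (ring C bond C1–C2). Ring C is closed in this single intermolecular (4+2) cycloaddition, which gives the 3,3-dimethoxycyclohexa-1,4-diene 19. The doubly allylic ketal of 19 ionises to an arenium ion equivalent to a para-protonated anisole, which loses a proton from the ring CH2 group, so methanol is expelled and exactly one methoxy group remains at C2. The closest known reaction is the cycloaddition of 1,1-dimethoxy-3-silyloxybutadienes with 2-alkynoates to give 4-oxygenated 2-methoxy-6-alkylbenzoates; the enol ester used here is less electron-rich, which is why excess dienophile, high concentration and 120 °C are planned. No stereocentre is formed; the step needs regioselectivity, secured by the matched polarisation of diene and ynoate (methyl at C6 next to C1), and chemoselectivity, secured by neutral conditions that leave the hindered aryl esters and the benzyl groups untouched.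

Step 12
Reactants: 20 tetrabenzyl-protected tridepside
Product: 21 4-{4-[(2,4-dihydroxy-6-methylbenzoyl)oxy]-2-hydroxy-6-methylbenzoyloxy}-2-methoxy-6-methylbenzoic acid (CNP0283563.0)
Conditions: H2 (1 atm), 10% Pd/C, EtOAc/THF, rt
Reagents that add atoms: none
Why: Heterogeneous hydrogenolysis cleaves the benzylic C–O bonds of the three ethers and of the benzyl ester in one operation, whereas the aryl ester C–O bonds are not benzylic and survive, and the neutral room-temperature conditions avoid decarboxylation of the product acid.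

**Compound list**

1 | orsellinic acid (2,4-dihydroxy-6-methylbenzoic acid) | Cc1cc(O)cc(O)c1C(=O)O | starting material
2 | benzyl bromide | BrCc1ccccc1 | starting material
3 | benzyl 2,4-bis(benzyloxy)-6-methylbenzoate | Cc1cc(OCc2ccccc2)cc(OCc2ccccc2)c1C(=O)OCc1ccccc1 | intermediate
4 | 2,4-bis(benzyloxy)-6-methylbenzoic acid | Cc1cc(OCc2ccccc2)cc(OCc2ccccc2)c1C(=O)O | intermediate
5 | allyl bromide | C=CCBr | starting material
6 | allyl 2,4-dihydroxy-6-methylbenzoate | Cc1cc(O)cc(O)c1C(=O)OCC=C | intermediate
7 | 2,4-bis(benzyloxy)-6-methylbenzoic trifluoroacetic anhydride | Cc1cc(OCc2ccccc2)cc(OCc2ccccc2)c1C(=O)OC(=O)C(F)(F)F | intermediate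
8 | allyl 4-[2,4-bis(benzyloxy)-6-methylbenzoyloxy]-2-hydroxy-6-methylbenzoate | C=CCOC(=O)c1c(C)cc(OC(=O)c2c(C)cc(OCc3ccccc3)cc2OCc2ccccc2)cc1O | intermediate
9 | allyl 2-(benzyloxy)-4-[2,4-bis(benzyloxy)-6-methylbenzoyloxy]-6-methylbenzoate | C=CCOC(=O)c1c(C)cc(OC(=O)c2c(C)cc(OCc3ccccc3)cc2OCc2ccccc2)cc1OCc1ccccc1 | intermediate
10 | 2-(benzyloxy)-4-[2,4-bis(benzyloxy)-6-methylbenzoyloxy]-6-methylbenzoic acid | OC(=O)c1c(C)cc(OC(=O)c2c(C)cc(OCc3ccccc3)cc2OCc2ccccc2)cc1OCc1ccccc1 | intermediate
11 | 2-(benzyloxy)-4-[2,4-bis(benzyloxy)-6-methylbenzoyloxy]-6-methylbenzoyl chloride | ClC(=O)c1c(C)cc(OC(=O)c2c(C)cc(OCc3ccccc3)cc2OCc2ccccc2)cc1OCc1ccccc1 | intermediate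
12 | 1,1-dimethoxyethene | COC(=C)OC | starting material
13 | acetyl chloride | CC(=O)Cl | starting material
14 | 4,4-dimethoxybut-3-en-2-one | CC(=O)C=C(OC)OC | intermediate
15 | potassium 4,4-dimethoxybuta-1,3-dien-2-olate | [K+].[O-]C(=C)C=C(OC)OC | intermediate
16 | 4,4-dimethoxybuta-1,3-dien-2-yl 2-(benzyloxy)-4-[2,4-bis(benzyloxy)-6-methylbenzoyloxy]-6-methylbenzoate | COC(OC)=CC(=C)OC(=O)c1c(C)cc(OC(=O)c2c(C)cc(OCc3ccccc3)cc2OCc2ccccc2)cc1OCc1ccccc1 | intermediate
17 | but-2-ynoic acid | CC#CC(=O)O | starting material
18 | benzyl but-2-ynoate | CC#CC(=O)OCc1ccccc1 | intermediate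
19 | benzyl 4-{2-(benzyloxy)-4-[2,4-bis(benzyloxy)-6-methylbenzoyloxy]-6-methylbenzoyloxy}-6,6-dimethoxy-2-methylcyclohexa-1,4-diene-1-carboxylate | COC1(OC)C=C(OC(=O)c2c(C)cc(OC(=O)c3c(C)cc(OCc4ccccc4)cc3OCc3ccccc3)cc2OCc2ccccc2)CC(C)=C1C(=O)OCc1ccccc1 | intermediate
20 | benzyl 4-{2-(benzyloxy)-4-[2,4-bis(benzyloxy)-6-methylbenzoyloxy]-6-methylbenzoyloxy}-2-methoxy-6-methylbenzoate | COc1cc(OC(=O)c2c(C)cc(OC(=O)c3c(C)cc(OCc4ccccc4)cc3OCc3ccccc3)cc2OCc2ccccc2)cc(C)c1C(=O)OCc1ccccc1 | intermediate
21 | 4-{4-[(2,4-dihydroxy-6-methylbenzoyl)oxy]-2-hydroxy-6-methylbenzoyloxy}-2-methoxy-6-methylbenzoic acid | COc1cc(OC(=O)c2c(C)cc(OC(=O)c3c(C)cc(O)cc3O)cc2O)cc(C)c1C(=O)O | target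

**Step count and risk**

Total step count: 12. Longest linear sequence: 9 steps (steps 1, 2, 4, 5, 6, 7, 9, 11, 12).

Steps most likely to fail:

1. Step 11. The cycloaddition may be too slow, because the acyloxy group activates the diene less than a silyloxy group and the ynoate carries a β-methyl group. The enol-ester ketene acetal could then be lost first to trace-acid hydrolysis, acyl transfer or oligomerisation. Fallback, setting out from 15 (the dienolate made from 14 as in step 9) and 18, and coming back at 20: the dienolate is trapped with t-BuMe2SiCl to give the electron-rich silyl diene tert-butyl[(4,4-dimethoxybuta-1,3-dien-2-yl)oxy]dimethylsilane F1. F1 is heated with 18 to give the cycloadduct benzyl 4-[(tert-butyldimethylsilyl)oxy]-6,6-dimethoxy-2-methylcyclohexa-1,4-diene-1-carboxylate F2, which loses methanol to the aryl silyl ether benzyl 4-[(tert-butyldimethylsilyl)oxy]-2-methoxy-6-methylbenzoate F3. Bu4NF in THF frees the phenol benzyl 4-hydroxy-2-methoxy-6-methylbenzoate F4, which is acylated with acid chloride 11 (Et3N, DMAP cat., CH2Cl2) to give 20. Ring C is still built by the same cycloaddition, but the B–C ester bond is made after ring formation.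

2. Step 9. Enolate acylation may go partly on carbon, the enolate or residual amide base may attack the depside ester, and the ketene acetal may hydrolyse during isolation. Fallback, setting out from 14 and 10 and coming back at 16: 14 is silylated (Me3SiCl, Et3N, ZnCl2 cat.) to [(4,4-dimethoxybuta-1,3-dien-2-yl)oxy]trimethylsilane F5. Acid 10 is converted with cyanuric fluoride and pyridine into 2-(benzyloxy)-4-[2,4-bis(benzyloxy)-6-methylbenzoyloxy]-6-methylbenzoyl fluoride F6. F5 and F6 are combined with catalytic anhydrous Bu4NF in THF, where fluoride releases the naked dienolate, which is acylated on oxygen by the acyl fluoride with loss of Me3SiF. This is the known fluoride-catalysed enol ester synthesis from silyl enol ethers and acyl fluorides, and it avoids strong base.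

3. Step 4. Discrimination between the two phenols of 6 may be incomplete (2-O- or bis-acylation), trifluoroacetic acid may erode the benzyl ethers, and the later alkylation of the chelated phenol in step 5 may be sluggish. Fallback, setting out from 6 and 4 and coming back at 9: 6 is silylated at the unchelated 4-OH (t-BuMe2SiCl, imidazole, CH2Cl2) to allyl 4-[(tert-butyldimethylsilyl)oxy]-2-hydroxy-6-methylbenzoate F7. The chelated 2-OH is benzylated under Mitsunobu conditions (BnOH, PPh3, DIAD, THF) to allyl 2-(benzyloxy)-4-[(tert-butyldimethylsilyl)oxy]-6-methylbenzoate F8. Bu4NF/AcOH gives allyl 2-(benzyloxy)-4-hydroxy-6-methylbenzoate F9. Acid 4 is converted with oxalyl chloride and DMF (cat.) into 2,4-bis(benzyloxy)-6-methylbenzoyl chloride F10, and F9 is acylated with F10 (Et3N, DMAP cat., CH2Cl2) to give 9 directly. Selectivity then comes from a single free phenol instead of chelation control.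

**Further compounds**

F1 | step 11 | tert-butyl[(4,4-dimethoxybuta-1,3-dien-2-yl)oxy]dimethylsilane | COC(OC)=CC(=C)O[Si](C)(C)C(C)(C)C
F2 | step 11 | benzyl 4-[(tert-butyldimethylsilyl)oxy]-6,6-dimethoxy-2-methylcyclohexa-1,4-diene-1-carboxylate | COC1(OC)C=C(O[Si](C)(C)C(C)(C)C)CC(C)=C1C(=O)OCc1ccccc1
F3 | step 11 | benzyl 4-[(tert-butyldimethylsilyl)oxy]-2-methoxy-6-methylbenzoate | COc1cc(O[Si](C)(C)C(C)(C)C)cc(C)c1C(=O)OCc1ccccc1
F4 | step 11 | benzyl 4-hydroxy-2-methoxy-6-methylbenzoate | COc1cc(O)cc(C)c1C(=O)OCc1ccccc1
F5 | step 9 | [(4,4-dimethoxybuta-1,3-dien-2-yl)oxy]trimethylsilane | COC(OC)=CC(=C)O[Si](C)(C)C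
F6 | step 9 | 2-(benzyloxy)-4-[2,4-bis(benzyloxy)-6-methylbenzoyloxy]-6-methylbenzoyl fluoride | FC(=O)c1c(C)cc(OC(=O)c2c(C)cc(OCc3ccccc3)cc2OCc2ccccc2)cc1OCc1ccccc1
F7 | step 4 | allyl 4-[(tert-butyldimethylsilyl)oxy]-2-hydroxy-6-methylbenzoate | C=CCOC(=O)c1c(C)cc(O[Si](C)(C)C(C)(C)C)cc1O
F8 | step 4 | allyl 2-(benzyloxy)-4-[(tert-butyldimethylsilyl)oxy]-6-methylbenzoate | C=CCOC(=O)c1c(C)cc(O[Si](C)(C)C(C)(C)C)cc1OCc1ccccc1
F9 | step 4 | allyl 2-(benzyloxy)-4-hydroxy-6-methylbenzoate | C=CCOC(=O)c1c(C)cc(O)cc1OCc1ccccc1
F10 | step 4 | 2,4-bis(benzyloxy)-6-methylbenzoyl chloride | Cc1cc(OCc2ccccc2)cc(OCc2ccccc2)c1C(=O)Cl
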